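**Retrosynthetic overview**

1. The side-chain bond C1′–C2′ (the CH2 on quinone C3 to the first alkene carbon) is cut to give 2-(chloromethyl)-3-methyl-1,4-naphthoquinone 2 and the C38 terminal alkyne 23. One flask joins them: Zr-catalysed methylalumination of 23, then cross-coupling with 2 under zerovalent nickel. This operation also installs the C3′ methyl group, fixes the E geometry of C2′=C3′ and delivers the quinone at its final oxidation level without protecting groups.
2. Enabling feature: C1′ is a CH2 on C3 of quinone ring B, allylic to C2=C3 and vinylogous alpha to the C4 carbonyl, so its chloride adds readily to zerovalent nickel. C2′(H)=C3′(CH3) is an E-trisubstituted alkene, the exact retron of syn CH3–Al addition to a terminal alkyne C2′≡C3′.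
3. Alkyne 23 comes from a sulfone-mediated allyl–allyl union of the C15 tail sulfone 12 with the C23 head bromide 19, followed by reductive desulfonylation and desilylation.
4. Sulfone 12 comes from (S)-citronellyl bromide, the source of the only stereocentre, by propargylation with a triisopropylsilyl-capped reagent and a first methylalumination/formaldehyde trapping. Bromide 19 comes from all-E geranylgeraniol by propargylation with a trimethylsilyl-capped reagent and terminal allylic oxidation.
5. No ring is formed in the route: ring A (benzo) and ring B (quinone) are bought together in menadione and only chloromethylated at C3.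

Key step: step 14

Remark: side-chain carbons are numbered C1′ (the CH2 on quinone C3) to C32′; commercial all-E geranylgeraniol and (S)-citronellyl bromide are taken as isomerically pure, and sulfone 21 is expected as both epimers at its sulfonyl-bearing carbon, which is removed in step 12.

**Route**

Step 1
Reactants: 1 menadione (2-methyl-1,4-naphthoquinone)
Product: 2 2-(chloromethyl)-3-methyl-1,4-naphthoquinone
Conditions: 37% aq. HCHO, HCl (g), AcOH, rt
Reagents that add atoms: formaldehyde C=O; hydrogen chloride Cl
Why: Blanc-type chloromethylation at C3, the only free CH of quinone ring B, is a known reaction of menadione and should give the allylic chloride directly.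

Step 2
Reactants: 3 (S)-citronellyl bromide [(S)-8-bromo-2,6-dimethyloct-2-ene]; 4 1-(triisopropylsilyl)propyne
Product: 6 (R)-(6,10-dimethylundec-9-en-1-yn-1-yl)tri(propan-2-yl)silane, via lithiated triisopropylsilylpropyne 5 (not isolated)
Conditions: 4, n-BuLi, THF, −20 → 0 °C; then 3, THF/DMPU, −78 °C → rt
Reagents that add atoms: none
Why: SN2 alkylation of the propargylic lithium reagent by an unactivated primary bromide, in which the bulky triisopropylsilyl group directs attack to the propargylic carbon and suppresses allenyl products at the temperature this less reactive electrophile needs, leaves the remote stereocentre untouched (its descriptor changes from S to R only through the priority rules).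

Step 3
Reactants: 6 (R)-(6,10-dimethylundec-9-en-1-yn-1-yl)tri(propan-2-yl)silane
Product: 7 (R)-6,10-dimethylundec-9-en-1-yne
Conditions: n-Bu4NF (TBAF), THF, 0 °C → rt; aq. NH4Cl work-up
Reagents that add atoms: none
Why: Fluoride-induced cleavage of the alkynyl C–Si bond is the standard protodesilylation of a triisopropylsilyl alkyne and touches nothing else in the molecule.

Step 4
Reactants: 7 (R)-6,10-dimethylundec-9-en-1-yne
Product: 10 (2E,7R)-3,7,11-trimethyldodeca-2,10-dien-1-ol, via alkenylalane 8 (not isolated), via lithium alanate 9 (not isolated)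
Conditions: Me3Al, Cp2ZrCl2 (cat.), CH2Cl2, 0 °C → rt; then n-BuLi, THF, −78 °C; (CH2O)n, → rt; aq. potassium sodium tartrate (KNaC4H4O6) work-up
Reagents that add atoms: trimethylaluminium C[Al](C)C; formaldehyde (as paraformaldehyde) C=O
Why: Negishi carboalumination adds CH3–Al syn across the terminal alkyne with aluminium on the terminal carbon, and hydroxymethylation of the derived alanate proceeds with retention, so the E-trisubstituted allylic alcohol should result while the trisubstituted alkene is inert.

Step 5
Reactants: 10 (2E,7R)-3,7,11-trimethyldodeca-2,10-dien-1-ol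
Product: 11 (2E,7R)-1-bromo-3,7,11-trimethyldodeca-2,10-diene
Conditions: PBr3, pyridine (cat.), Et2O, 0 °C
Reagents that add atoms: phosphorus tribromide BrP(Br)Br
Why: Low-temperature bromination of a primary allylic alcohol through its phosphite ester is an SN2 process that should keep the alkene position and E geometry.

Step 6
Reactants: 11 (2E,7R)-1-bromo-3,7,11-trimethyldodeca-2,10-diene
Product: 12 [(2E,7R)-3,7,11-trimethyldodeca-2,10-dien-1-yl]sulfonylbenzene
Conditions: PhSO2Na, DMF, rt
Reagents that add atoms: sodium benzenesulfinate [Na+].[O-]S(=O)c1ccccc1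
Why: S-alkylation of the sulfinate anion by a primary allylic bromide is the standard route to allylic phenyl sulfones and proceeds by SN2 displacement.

Step 7
Reactants: 13 all-E geranylgeraniol [(2E,6E,10E)-3,7,11,15-tetramethylhexadeca-2,6,10,14-tetraen-1-ol]
Product: 14 (2E,6E,10E)-1-bromo-3,7,11,15-tetramethylhexadeca-2,6,10,14-tetraene
Conditions: PBr3, Et2O, 0 °C
Reagents that add atoms: phosphorus tribromide BrP(Br)Br
Why: The same SN2 allylic bromination as in step 5 is routine for polyprenols and should preserve all three E alkenes.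

Step 8
Reactants: 14 (2E,6E,10E)-1-bromo-3,7,11,15-tetramethylhexadeca-2,6,10,14-tetraene; 15 1-(trimethylsilyl)propyne
Product: 17 trimethyl[(5E,9E,13E)-6,10,14,18-tetramethylnonadeca-5,9,13,17-tetraen-1-yn-1-yl]silane, via lithiated trimethylsilylpropyne 16 (not isolated)
Conditions: 15, n-BuLi, THF, −78 → −20 °C; then 14, −78 → 0 °C
Reagents that add atoms: none
Why: The trimethylsilyl-capped propargyl lithium reagent alkylates reactive primary polyprenyl halides at low temperature at the alpha carbon (SN2, no allylic transposition), a known way to add the three-carbon alkyne unit to a polyprenyl chain.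

Step 9
Reactants: 17 trimethyl[(5E,9E,13E)-6,10,14,18-tetramethylnonadeca-5,9,13,17-tetraen-1-yn-1-yl]silane
Product: 18 (2E,6E,10E,14E)-2,6,10,14-tetramethyl-19-(trimethylsilyl)nonadeca-2,6,10,14-tetraen-18-yn-1-ol
Conditions: SeO2 (cat.), t-BuOOH, salicylic acid (cat.), CH2Cl2, 0 °C → rt
Reagents that add atoms: selenium dioxide O=[Se]=O (catalytic oxygen carrier); tert-butyl hydroperoxide CC(C)(C)OO (stoichiometric oxygen source)
Why: Riley allylic oxidation (ene reaction then [2,3]-sigmatropic shift) is known to favour the E methyl group of the terminal isopropylidene unit of polyprenyl chains, which should give the E allylic alcohol.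

Step 10
Reactants: 18 (2E,6E,10E,14E)-2,6,10,14-tetramethyl-19-(trimethylsilyl)nonadeca-2,6,10,14-tetraen-18-yn-1-ol
Product: 19 [(5E,9E,13E,17E)-19-bromo-6,10,14,18-tetramethylnonadeca-5,9,13,17-tetraen-1-yn-1-yl]trimethylsilane
Conditions: PBr3, Et2O, 0 °C
Reagents that add atoms: phosphorus tribromide BrP(Br)Br
Why: SN2 bromination of the primary allylic alcohol as in steps 5 and 7 should be tolerated by the silylalkyne and the other alkenes.

Step 11
Reactants: 12 [(2E,7R)-3,7,11-trimethyldodeca-2,10-dien-1-yl]sulfonylbenzene; 19 [(5E,9E,13E,17E)-19-bromo-6,10,14,18-tetramethylnonadeca-5,9,13,17-tetraen-1-yn-1-yl]trimethylsilane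
Product: 21 [(5E,9E,13E,17E,21E,26R)-6,10,14,18,22,26,30-heptamethyl-20-(phenylsulfonyl)hentriaconta-5,9,13,17,21,29-hexaen-1-yn-1-yl]trimethylsilane (both C20 epimers), via lithiated sulfone 20 (not isolated)
Conditions: 12, n-BuLi, THF/DMPU, −78 °C; then 19, −78 → −20 °C
Reagents that add atoms: none
Why: Biellmann-type alkylation of the alpha-sulfonyl allyl anion at its alpha carbon by a primary allylic bromide (SN2) is the classical head-to-tail polyprenyl union; the new sulfonyl-bearing centre is uncontrolled and is erased in step 12.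

Step 12
Reactants: 21 [(5E,9E,13E,17E,21E,26R)-6,10,14,18,22,26,30-heptamethyl-20-(phenylsulfonyl)hentriaconta-5,9,13,17,21,29-hexaen-1-yn-1-yl]trimethylsilane
Product: 22 trimethyl[(5E,9E,13E,17E,21E,26R)-6,10,14,18,22,26,30-heptamethylhentriaconta-5,9,13,17,21,29-hexaen-1-yn-1-yl]silane
Conditions: PdCl2(dppp) (cat.), LiBHEt3, THF, 0 °C
Reagents that add atoms: none
Why: Palladium-catalysed reductive desulfonylation ionises the allylic sulfone to a pi-allyl complex and delivers hydride to the less substituted terminus (C20), which should keep the C21=C22 alkene in place and E, while the silylalkyne is inert to the borohydride.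

Step 13
Reactants: 22 trimethyl[(5E,9E,13E,17E,21E,26R)-6,10,14,18,22,26,30-heptamethylhentriaconta-5,9,13,17,21,29-hexaen-1-yn-1-yl]silane
Product: 23 (5E,9E,13E,17E,21E,26R)-6,10,14,18,22,26,30-heptamethylhentriaconta-5,9,13,17,21,29-hexaen-1-yne
Conditions: K2CO3, MeOH/THF, rt
Reagents that add atoms: none
Why: Base-catalysed methanolysis of the trimethylsilyl alkynyl C–Si bond is a standard protodesilylation and should free the terminal alkyne needed for carbometalation.

Step 14
Reactants: 23 (5E,9E,13E,17E,21E,26R)-6,10,14,18,22,26,30-heptamethylhentriaconta-5,9,13,17,21,29-hexaen-1-yne; 2 2-(chloromethyl)-3-methyl-1,4-naphthoquinone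
Product: 25 2-methyl-3-[(2E,6E,10E,14E,18E,22E,27R)-3,7,11,15,19,23,27,31-octamethyldotriaconta-2,6,10,14,18,22,30-heptaen-1-yl]naphthalene-1,4-dione, via alkenylalane 24 (not isolated)
Conditions: 23, Me3Al, Cp2ZrCl2 (cat.), ClCH2CH2Cl, 0 °C → rt; volatiles and excess Me3Al removed in vacuo, hexane; then 2, NiCl2(PPh3)2 (cat.) pre-reduced with n-BuLi to zerovalent nickel, THF, −20 °C → rt
Reagents that add atoms: trimethylaluminium C[Al](C)C
Why: Cp2ZrCl2-catalysed methylalumination adds CH3–Al syn across the terminal C≡C of 23, with aluminium on the terminal carbon and methyl on the internal one, so alkenylalane 24 already carries the C3′ methyl group and the E geometry of C2′=C3′, and the six trisubstituted alkenes stay inert because this reagent carbometalates only terminal alkynes. Zerovalent nickel then inserts into the C–Cl bond of 2, which is activated as an allylic, vinylogous alpha-chloroketone position on quinone ring B, the alkenyl group passes from aluminium to nickel in preference to methyl, and reductive elimination forms the C1′–C2′ bond with retention of alkene geometry. The closest known reaction type is the nickel-catalysed cross-coupling of carboalumination-derived alkenylalanes with chloromethylated para-quinones and benzylic chlorides used for prenylated quinones. No ring is closed and no stereocentre is formed; the only new stereoelement, the E alkene, is controlled by the syn mode of carbometalation, and C27′ is remote and untouched. The step needs regioselective methylalumination (secured by the unhindered terminal alkyne), C–Cl coupling in preference to addition at the quinone carbonyls (secured by the low nucleophilicity of the alane, removal of excess Me3Al and fast nickel catalysis at low temperature) and no allylic transposition (secured because attack at ring carbon C3 would destroy the enedione conjugation).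

**Compound list**

1 | menadione (2-methyl-1,4-naphthoquinone) | CC1=CC(=O)c2ccccc2C1=O | starting material
2 | 2-(chloromethyl)-3-methyl-1,4-naphthoquinone | ClCC1=C(C)C(=O)c2ccccc2C1=O | intermediate
3 | (S)-citronellyl bromide [(S)-8-bromo-2,6-dimethyloct-2-ene] | CC(C)=CCC[C@H](C)CCBr | starting material
4 | 1-(triisopropylsilyl)propyne | CC#C[Si](C(C)C)(C(C)C)C(C)C | starting material
5 | [3-(triisopropylsilyl)prop-2-yn-1-yl]lithium | [Li]CC#C[Si](C(C)C)(C(C)C)C(C)C | intermediate
6 | (R)-(6,10-dimethylundec-9-en-1-yn-1-yl)tri(propan-2-yl)silane | CC(C)=CCC[C@H](C)CCCC#C[Si](C(C)C)(C(C)C)C(C)C | intermediate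
7 | (R)-6,10-dimethylundec-9-en-1-yne | CC(C)=CCC[C@H](C)CCCC#C | intermediate
8 | dimethyl[(1E,6R)-2,6,10-trimethylundeca-1,9-dien-1-yl]alane | CC(C)=CCC[C@H](C)CCC/C(C)=C/[Al](C)C | intermediate
9 | lithium butyldimethyl[(1E,6R)-2,6,10-trimethylundeca-1,9-dien-1-yl]alanate | CC(C)=CCC[C@H](C)CCC/C(C)=C/[Al-](C)(C)CCCC.[Li+] | intermediate
10 | (2E,7R)-3,7,11-trimethyldodeca-2,10-dien-1-ol | CC(C)=CCC[C@H](C)CCC/C(C)=C/CO | intermediate
11 | (2E,7R)-1-bromo-3,7,11-trimethyldodeca-2,10-diene | CC(C)=CCC[C@H](C)CCC/C(C)=C/CBr | intermediate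
12 | [(2E,7R)-3,7,11-trimethyldodeca-2,10-dien-1-yl]sulfonylbenzene | CC(C)=CCC[C@H](C)CCC/C(C)=C/CS(=O)(=O)c1ccccc1 | intermediate
13 | all-E geranylgeraniol [(2E,6E,10E)-3,7,11,15-tetramethylhexadeca-2,6,10,14-tetraen-1-ol] | CC(C)=CCC/C(C)=C/CC/C(C)=C/CC/C(C)=C/CO | starting material
14 | (2E,6E,10E)-1-bromo-3,7,11,15-tetramethylhexadeca-2,6,10,14-tetraene | CC(C)=CCC/C(C)=C/CC/C(C)=C/CC/C(C)=C/CBr | intermediate
15 | 1-(trimethylsilyl)propyne | CC#C[Si](C)(C)C | starting material
16 | [3-(trimethylsilyl)prop-2-yn-1-yl]lithium | [Li]CC#C[Si](C)(C)C | intermediate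
17 | trimethyl[(5E,9E,13E)-6,10,14,18-tetramethylnonadeca-5,9,13,17-tetraen-1-yn-1-yl]silane | CC(C)=CCC/C(C)=C/CC/C(C)=C/CC/C(C)=C/CCC#C[Si](C)(C)C | intermediate
18 | (2E,6E,10E,14E)-2,6,10,14-tetramethyl-19-(trimethylsilyl)nonadeca-2,6,10,14-tetraen-18-yn-1-ol | OC/C(C)=C/CC/C(C)=C/CC/C(C)=C/CC/C(C)=C/CCC#C[Si](C)(C)C | intermediate
19 | [(5E,9E,13E,17E)-19-bromo-6,10,14,18-tetramethylnonadeca-5,9,13,17-tetraen-1-yn-1-yl]trimethylsilane | BrC/C(C)=C/CC/C(C)=C/CC/C(C)=C/CC/C(C)=C/CCC#C[Si](C)(C)C | intermediate
20 | [(2E,7R)-1-(phenylsulfonyl)-3,7,11-trimethyldodeca-2,10-dien-1-yl]lithium | CC(C)=CCC[C@H](C)CCC/C(C)=C/C([Li])S(=O)(=O)c1ccccc1 | intermediate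
21 | [(5E,9E,13E,17E,21E,26R)-6,10,14,18,22,26,30-heptamethyl-20-(phenylsulfonyl)hentriaconta-5,9,13,17,21,29-hexaen-1-yn-1-yl]trimethylsilane (both C20 epimers) | CC(C)=CCC[C@H](C)CCC/C(C)=C/C(C/C(C)=C/CC/C(C)=C/CC/C(C)=C/CC/C(C)=C/CCC#C[Si](C)(C)C)S(=O)(=O)c1ccccc1 | intermediate
22 | trimethyl[(5E,9E,13E,17E,21E,26R)-6,10,14,18,22,26,30-heptamethylhentriaconta-5,9,13,17,21,29-hexaen-1-yn-1-yl]silane | CC(C)=CCC[C@H](C)CCC/C(C)=C/CC/C(C)=C/CC/C(C)=C/CC/C(C)=C/CC/C(C)=C/CCC#C[Si](C)(C)C | intermediate
23 | (5E,9E,13E,17E,21E,26R)-6,10,14,18,22,26,30-heptamethylhentriaconta-5,9,13,17,21,29-hexaen-1-yne | CC(C)=CCC[C@H](C)CCC/C(C)=C/CC/C(C)=C/CC/C(C)=C/CC/C(C)=C/CC/C(C)=C/CCC#C | intermediate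
24 | dimethyl[(1E,5E,9E,13E,17E,21E,26R)-2,6,10,14,18,22,26,30-octamethylhentriaconta-1,5,9,13,17,21,29-heptaen-1-yl]alane | CC(C)=CCC[C@H](C)CCC/C(C)=C/CC/C(C)=C/CC/C(C)=C/CC/C(C)=C/CC/C(C)=C/CC/C(C)=C/[Al](C)C | intermediate
25 | 2-methyl-3-[(2E,6E,10E,14E,18E,22E,27R)-3,7,11,15,19,23,27,31-octamethyldotriaconta-2,6,10,14,18,22,30-heptaen-1-yl]naphthalene-1,4-dione | CC(C)=CCC[C@H](C)CCC/C(C)=C/CC/C(C)=C/CC/C(C)=C/CC/C(C)=C/CC/C(C)=C/CC/C(C)=C/CC1=C(C)C(=O)c2ccccc2C1=O | target

**Step count**

Total step count: 14 steps.
Longest linear sequence: 9 steps, from (S)-citronellyl bromide 3 (steps 2, 3, 4, 5, 6, 11, 12, 13, 14).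

**Steps most likely to fail, with fallbacks**

1. Step 9. The allylic oxidation may spread to the allylic positions of the three internal alkenes, and the terminal alcohol may be oxidised further to the enal, so that conversion has to be kept low. The fallback sets out from 17 and returns to the route at 18. It replaces C–H oxidation by oxidative cleavage and re-olefination of the terminal alkene. N-Bromosuccinimide in aqueous THF at 0 °C should attack the terminal, most exposed alkene to give the racemic bromohydrin (6E,10E,14E)-3-bromo-2,6,10,14-tetramethyl-19-(trimethylsilyl)nonadeca-6,10,14-trien-18-yn-2-ol F1. NaH in THF should close it to the epoxide trimethyl[(5E,9E,13E)-16-(3,3-dimethyloxiran-2-yl)-6,10,14-trimethylhexadeca-5,9,13-trien-1-yn-1-yl]silane F2. HIO4 in aqueous THF should cleave the epoxide to the aldehyde (4E,8E,12E)-4,8,12-trimethyl-17-(trimethylsilyl)heptadeca-4,8,12-trien-16-ynal F3. A Wittig reaction with the stabilised ylide Ph3P=C(CH3)CO2Et in CH2Cl2 should give the E ester ethyl (2E,6E,10E,14E)-2,6,10,14-tetramethyl-19-(trimethylsilyl)nonadeca-2,6,10,14-tetraen-18-ynoate F4, and i-Bu2AlH in CH2Cl2 at −78 °C should reduce it to 18.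

2. Step 14. Electron transfer from the organometallic species to the free quinone, addition of the alane or of residual Me3Al to the quinone carbonyls, and methyl instead of alkenyl transfer may all compete with the desired coupling. The fallback sets out from 1 and from alkenylalane 24 and returns at 25. It forms the same bond at the protected hydroquinone oxidation level. Reduction of 1 with Na2S2O4 and methylation with Me2SO4/KOH should give 1,4-dimethoxy-2-methylnaphthalene F5. Chloromethylation (aq. HCHO, HCl) should give 2-(chloromethyl)-1,4-dimethoxy-3-methylnaphthalene F6. Coupling of this benzylic chloride with 24 under the same zerovalent nickel catalyst should give 1,4-dimethoxy-2-methyl-3-[(2E,6E,10E,14E,18E,22E,27R)-3,7,11,15,19,23,27,31-octamethyldotriaconta-2,6,10,14,18,22,30-heptaen-1-yl]naphthalene F7. Oxidative demethylation with (NH4)2Ce(NO3)6 in MeCN/H2O at 0 °C should then give 25.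

3. Step 12. Hydride may be delivered to the wrong terminus of the pi-allyl intermediate (alkene transposition), the C21=C22 geometry may erode through syn–anti interchange of the pi-allyl complex, and the palladium hydride may add to the alkyne. The fallback sets out from 10 and 19 and returns at 22. It joins the same two fragments without a sulfone, so steps 5, 6, 11 and 12 are bypassed. MsCl, LiCl and 2,4,6-collidine in DMF at 0 °C should convert 10 into (2E,7R)-1-chloro-3,7,11-trimethyldodeca-2,10-diene F8. Active barium (from BaI2 and lithium biphenylide) in THF at −78 °C should give [(2E,7R)-3,7,11-trimethyldodeca-2,10-dien-1-yl]barium chloride F9. This allylbarium reagent should couple at its alpha carbon with the primary allylic bromide 19, with retention of both alkene geometries, to give 22 directly.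

Further compounds
F1 | step 9 | (6E,10E,14E)-3-bromo-2,6,10,14-tetramethyl-19-(trimethylsilyl)nonadeca-6,10,14-trien-18-yn-2-ol (racemic) | CC(C)(O)C(Br)CC/C(C)=C/CC/C(C)=C/CC/C(C)=C/CCC#C[Si](C)(C)C
F2 | step 9 | trimethyl[(5E,9E,13E)-16-(3,3-dimethyloxiran-2-yl)-6,10,14-trimethylhexadeca-5,9,13-trien-1-yn-1-yl]silane (racemic) | CC1(C)OC1CC/C(C)=C/CC/C(C)=C/CC/C(C)=C/CCC#C[Si](C)(C)C
F3 | step 9 | (4E,8E,12E)-4,8,12-trimethyl-17-(trimethylsilyl)heptadeca-4,8,12-trien-16-ynal | O=CCC/C(C)=C/CC/C(C)=C/CC/C(C)=C/CCC#C[Si](C)(C)C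
F4 | step 9 | ethyl (2E,6E,10E,14E)-2,6,10,14-tetramethyl-19-(trimethylsilyl)nonadeca-2,6,10,14-tetraen-18-ynoate | CCOC(=O)/C(C)=C/CC/C(C)=C/CC/C(C)=C/CC/C(C)=C/CCC#C[Si](C)(C)C
F5 | step 14 | 1,4-dimethoxy-2-methylnaphthalene | COc1cc(C)c(OC)c2ccccc12
F6 | step 14 | 2-(chloromethyl)-1,4-dimethoxy-3-methylnaphthalene | COc1c(CCl)c(C)c(OC)c2ccccc12
F7 | step 14 | 1,4-dimethoxy-2-methyl-3-[(2E,6E,10E,14E,18E,22E,27R)-3,7,11,15,19,23,27,31-octamethyldotriaconta-2,6,10,14,18,22,30-heptaen-1-yl]naphthalene | CC(C)=CCC[C@H](C)CCC/C(C)=C/CC/C(C)=C/CC/C(C)=C/CC/C(C)=C/CC/C(C)=C/CC/C(C)=C/Cc1c(C)c(OC)c2ccccc2c1OC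
F8 | step 12 | (2E,7R)-1-chloro-3,7,11-trimethyldodeca-2,10-diene | CC(C)=CCC[C@H](C)CCC/C(C)=C/CCl
F9 | step 12 | [(2E,7R)-3,7,11-trimethyldodeca-2,10-dien-1-yl]barium chloride | CC(C)=CCC[C@H](C)CCC/C(C)=C/C[Ba]Cl
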